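## Structural features

Locants used throughout: C1 is the acetal carbon, O2 the ring oxygen, C3=C4 the enol ether, C4a and C11a the ring-fusion carbons, C5–C11 the remaining carbocyclic atoms, C12 the acetoxy carbinol and C13–C15 the enoate chain.

The target is a xenicane-type bicycle: a 2-acetoxy-3,4-dihydro-2H-pyran (C1, O2, C3, C4, C4a, C11a) fused through the C4a–C11a bond to a nine-membered carbocycle (C4a, C5–C11, C11a). The carbocycle carries an exocyclic methylene at C11, next to the ring fusion, and a trisubstituted 7,8-epoxide with a methyl group on C7. The epoxide is cis with respect to the ring bonds (C6 and C9 on the same side), so it derives from a ring-cis (Z) C7=C8 alkene. C1 (R), C11a (R) and C4a (S) are contiguous: the ring fusion is trans and the C1 acetoxy group is trans to the C11a–C11 bond. C12 (S) sits on the sp2 carbon C4 and is remote from the other centres, as are C7 (S) and C8 (R). The fragile groups are the acylal at C1, the enol ether whose allylic C12 acetate makes it a vinylogous acetal, the epoxide facing a transannular alkene, and C11a–H, which is allylic and α to the acetal. The real difficulty is the nine-membered ring with a defined alkene geometry, together with the order of the oxidation steps, so that epoxide, acylal and side chain are each introduced when the rest of the molecule tolerates the reagents. The key step uses the fact that C6–C7(CH3)–C8 is a 2-methylallyl unit inside the nine-membered ring with C5 directly attached to the ring-fusion carbon C4a. A π-allylpalladium complex over C6–C8, attacked at C6 by a stabilised carbanion at C5, closes the carbocycle and creates the C7=C8 alkene at the same time.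

## Logic of the disconnections

38 ⇒ 36 + 37. The C14=C15 double bond is cut (cross-metathesis). This leaves only an allyl group on C12 and keeps Lewis acids away from the epoxide and the acylal at the end. The forward step must react at the monosubstituted alkene only, not at the C11 methylene or the enol ether, and give the E-enoate.

36 ⇒ 35 ⇒ 33. The C12–O acetyl bond and then the C12–C13 bond are cut. C12 is far from every other stereocentre, so it is set by a chiral allylborane on the C4 aldehyde of 33 rather than by the substrate. The forward step needs reagent-controlled face selection under neutral conditions.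

33 ⇒ 31 (through 32). The acetyl–O bond at C1 is cut back to a silyl acetal. The exchange is placed at the formyl stage because only there is the lactol 32 stabilised as a vinylogous acid. Once C12 is sp3, a free lactol would open irreversibly to a dialdehyde. Fluoride unmasking spares the epoxide. The acetylation must give the anomer with the acetoxy group trans to the C11a substituent.

31 ⇒ 30. The two C–O bonds of the epoxide are cut. The epoxidation is placed while the enol ether is deactivated by the formyl group. The forward step needs chemoselectivity for the trisubstituted alkene and catalyst control of the face.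

30 ⇒ 28. The C4–C12 bond is cut (formylation of the enol ether). This removes the side-chain carbon and leaves the bare bicycle. The electrophile must attack only the enol ether and the silyl acetal must survive.

28 ⇒ 27. The two C5–H bonds are exchanged for the two sulfonyl groups that make C5 a soft carbon nucleophile. The forward step is a reductive desulfonylation that must leave three alkenes and the silyl acetal alone.

27 ⇒ 26. The C5–C6 bond is cut, opening the nine-membered ring to an isopropenyl carbinol carbonate and a bis-sulfonyl methine. The alkene is transposed from C7=C8 to C6=C7, which makes the electrophile available from a simple Grignard addition. The forward step must attack C6 and not C8, give the Z alkene, and beat oligomerisation. Checked atom by atom, 26 and 27 have the configuration of 38 at C1, C4a and C11a, so no structural correction is needed. The design change is the acetal group at C1: a silyl acetal, removable with fluoride, in place of an alkyl acetal that would need acid next to the epoxide.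

26 ⇒ 25 ⇒ 20 + 23. The carbonate C–O bond and the C10–C11 bond are cut (sp2–sp3 coupling of a vinyl triflate with an alkylborane). This delivers the exocyclic methylene without a ketone methylenation next to the epimerisable C11a and divides the molecule into the pyran 20 and the five-carbon dienol 23. The hydroboration must select the vinyl group of 23 over its isopropenyl group. The configuration at C8 is irrelevant.

23 ⇒ 21 + 22. The C7–C8 bond is cut (1,2-addition). Both partners are commercial.

20 ⇒ 18 ⇒ 17 ⇒ 15 ⇒ 13 ⇒ 9 + 10. In turn: the vinyl triflate goes back to a methyl ketone, the enol ether to a methyl acetal at C3, the silyl acetal at C1 to a lactone carbonyl, and the C11a–C11 bond is cut (aldol). With C1 as the lactone carbonyl, C11a is the only enolisable carbon and only C3 can become the enol ether carbon. This removes the regiochemical ambiguity of a 1,5-dialdehyde. The forward steps need a trans-selective aldol, ionisation of the methoxy group at C3 only, and kinetic enolisation of the methyl ketone.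

9 ⇒ 7 ⇒ 6 ⇒ 3 + 4. The lactone C–O bond and the C4a–C5 bond are cut (Michael addition). The single stereocentre C4a is set by an amine catalyst, and the two arms of the chain are told apart by their oxidation levels (acetal against silyl ether). The forward step needs enantiofacial control.

3 ⇒ 1 + 2. The C4=C4a double bond is cut (cross-metathesis) to two commercial alkenes.

## Other disconnections considered

Alternative 1: The cuts are the O2–C1 bond and the C4a–C11a bond. In the forward direction, heating an open-chain precursor that ends in a dioxinone would unmask an acyl ketene, which the C3 hydroxyl would trap as a 13-membered β-keto lactone. The doubly activated C11a would then add across the ring to C4a of an unsaturated nitrile and give A1. In its favour, both rings and the ring-fusion bond would arise from a linear chain in one operation, without an activating reagent. The epoxide would be made on an open chain, where the Shi epoxidation of a trisubstituted alkene is at its most reliable. On that point it is better than the chosen plan, which epoxidises inside a medium ring. C11 arrives as a ketone ready for methylenation, which is the equal of the chosen plan's triflate coupling. Against it here, A1 has C1 as a lactone carbonyl, C3 as a saturated CH2–O and C4 as an sp3 nitrile carbon. Reaching the acylal and enol ether needs a partial reduction, a dehydrogenation across C3–C4 and conversion of the nitrile to the side chain, all in the presence of the epoxide. The trans ring fusion and the C4 configuration would depend on the conformation of a 13-membered ring, which is hard to predict, and C11a of the β-keto lactone is configurationally labile. In comparison, the alternative builds the core in fewer ring-forming steps, but the chosen plan reaches the correct oxidation pattern at C1, C3 and C4 directly and sets C4a by a catalyst. Overall the step count should be no better.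

Alternative 2: The cut is the C9–C10 bond, read backwards as a Claisen rearrangement, with the stereochemistry taken from a chiral-pool monoterpene. In the forward direction, heating a seven-membered cyclic ether that carries an exocyclic enol ether and a vinyl group would form C9–C10, break O–C7 and give the nine-membered ketone A2 with the Z alkene. In its favour, the ring is formed by an intramolecular pericyclic reaction that needs no high dilution. The Z geometry is fixed by the cyclic transition state. On security of ring formation it is the better of the two plans. On alkene geometry and on the source of absolute configuration it is equal. The C12 carbon is already in place as the methylene on C4. Against it here, A2 holds C1 and C3 as primary silyl ethers. After oxidation to a 1,5-dialdehyde it is undecided which aldehyde becomes the acetal and which the enol ether, the very ambiguity the chosen route avoids through the lactone oxidation level. The C4 methylene must be moved into the ring and oxidised, and C11 must be methylenated next to C11a. The sequence from the terpene to the rearrangement substrate is long. In comparison, the alternative is mechanistically more reliable at the ring-closing step, but weaker on the heterocycle and on step economy.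

Alternative 3: The cut is the C6–C7 bond. In the forward direction, hydroboration of a vinyl group on C4a and intramolecular palladium-catalysed coupling of the C6 borane with a (Z)-iodoalkene at C7 would give A3. In its favour, the alkene geometry is fixed before the ring is closed. On that point it is better than the chosen plan, which relies on equilibration of π-allyl isomers. No sulfones have to be removed and the C4 carbon is present as an ester, which saves the desulfonylation and the formylation. Against it here, nine-membered rings are the least favourable size for B-alkyl coupling, so β-hydride loss, protodeboronation and dimerisation would compete. The Z-trisubstituted iodoalkene needs its own stereoselective synthesis. The C11 ketal of A3 must be removed with acid in the presence of an enol ether and an acetal before methylenation. In comparison, the two plans are equal in convergence. The chosen plan gets ring and alkene from an isopropenyl carbinol made in one step and tolerates both C8 epimers. The alternative would pay for its preset geometry with a longer fragment synthesis and two extra steps at C11.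

Key step: step 13

Assumption: the silyl acetal at C1 is drawn throughout as the anomer with the oxygen trans to the C11a substituent. If step 6 gives the other anomer or a mixture this is of no consequence, because C1 is equilibrated as the lactol and fixed only in step 17. The C3 epimers of 9–15, the C11 epimers of 12–17 and the C8 epimers of 23–26 are all carried on together.

## Steps

Step 1
Reactants: 1 tert-butyl(but-3-en-1-yloxy)dimethylsilane; 2 (E)-but-2-enal
Product: 3 (E)-5-[(tert-butyldimethylsilyl)oxy]pent-2-enal
Conditions: second-generation Grubbs catalyst (H2IMes)(PCy3)Cl2Ru=CHPh (2 mol%), 2 (3 equiv), CH2Cl2, 40 °C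
Reagents that add atoms: none
Why: Cross-metathesis of a terminal alkene with a conjugated aldehyde should give the E-enal, with propene leaving as a gas.

Step 2
Reactants: 3 (E)-5-[(tert-butyldimethylsilyl)oxy]pent-2-enal; 4 bis(phenylsulfonyl)methane
Product: 6 (S)-tert-butyl{[3-(bis(phenylsulfonyl)methyl)-5,5-dimethoxypentyl]oxy}dimethylsilane, via aldehyde 5 (not isolated)
Conditions: (R)-α,α-diphenylprolinol trimethylsilyl ether (10 mol%), toluene, rt; then HC(OMe)3, PPTS (cat.), MeOH, 0 °C
Reagents that add atoms: trimethyl orthoformate, COC(OC)OC; methanol, CO
Why: Iminium-catalysed Michael addition of the sulfone carbon acid to the enal sets C4a; the diphenyl(silyloxy)methyl group of the (R)-catalyst shields one face of the E-iminium ion, so the nucleophile adds to the other face of the β-carbon and gives the S adduct. The aldehyde is trapped at once as its dimethyl acetal, which stops retro-Michael loss and keeps C3 at the aldehyde level.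

Step 3
Reactants: 6 (S)-tert-butyl{[3-(bis(phenylsulfonyl)methyl)-5,5-dimethoxypentyl]oxy}dimethylsilane
Product: 7 (S)-3-[bis(phenylsulfonyl)methyl]-5,5-dimethoxypentan-1-ol
Conditions: Bu4NF, THF, 0 °C to rt
Reagents that add atoms: none
Why: Fluoride desilylation under non-acidic conditions frees the C1 hydroxyl without letting the δ-hydroxy acetal close to a cyclic mixed acetal, which acid would cause.

Step 4
Reactants: 7 (S)-3-[bis(phenylsulfonyl)methyl]-5,5-dimethoxypentan-1-ol
Product: 9 (4R)-4-[bis(phenylsulfonyl)methyl]-6-methoxytetrahydro-2H-pyran-2-one (both C6 epimers), via acid 8 (not isolated)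
Conditions: TEMPO (0.2 equiv), PhI(OAc)2 (2.5 equiv), NaHCO3, MeCN/H2O, 0 °C to rt; then camphorsulfonic acid (cat.), 4 Å molecular sieves, CH2Cl2, rt
Reagents that add atoms: water, O
Why: Nitroxyl-catalysed oxidation takes the primary alcohol to the acid under buffered conditions that spare the acetal; acid catalysis then lets the carboxyl group capture the oxocarbenium ion of the acetal as a six-membered pseudo-ester. C1 is now at the carboxyl level and C3 at the aldehyde level, which later decides where the enol ether forms.

Step 5
Reactants: 9 (4R)-4-[bis(phenylsulfonyl)methyl]-6-methoxytetrahydro-2H-pyran-2-one; 10 acetaldehyde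
Product: 13 3,4-trans-4-[bis(phenylsulfonyl)methyl]-6-methoxy-3-[1-(trimethylsilyloxy)ethyl]tetrahydro-2H-pyran-2-one, via dilithium dianion 11 (not isolated), via dilithium aldolate 12 (not isolated)
Conditions: LiN(iPr)2 (2.2 equiv), THF, −78 °C; 10 (3 equiv), −78 °C; then Me3SiCl, Et3N, −78 to 0 °C
Reagents that add atoms: chlorotrimethylsilane, C[Si](C)(C)Cl
Why: Dianion aldol reaction: the first equivalent of base removes the sulfone C–H, which also rules out retro-Michael loss of the sulfone carbon from the enolate, and the second forms the lactone enolate at C11a, the only α-position. The aldehyde should approach anti to the C4a substituent and set the trans relation (C11a as in the target); silylation in the flask blocks retro-aldol cleavage, and the C11 configuration is irrelevant.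

Step 6
Reactants: 13 3,4-trans-4-[bis(phenylsulfonyl)methyl]-6-methoxy-3-[1-(trimethylsilyloxy)ethyl]tetrahydro-2H-pyran-2-one
Product: 15 tetrahydropyran bis-acetal with tert-butyldimethylsilyloxy at C1 and methoxy at C3 and 1-(trimethylsilyloxy)ethyl at C11a and bis(phenylsulfonyl)methyl at C4a, via aluminium lactolate 14 (not isolated)
Conditions: iBu2AlH (2.5 equiv), CH2Cl2, −78 °C; then 2,6-lutidine, tBuMe2SiOTf, −78 to −30 °C
Reagents that add atoms: tert-butyldimethylsilyl trifluoromethanesulfonate, CC(C)(C)[Si](C)(C)OS(=O)(=O)C(F)(F)F
Why: Partial reduction of the lactone gives an aluminium hemiacetal that is stable at −78 °C, and O-silylation in the flask (reductive silylation of an ester) gives the silyl acetal without ever freeing the lactol, which would lose methanol and open to a dialdehyde.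

Step 7
Reactants: 15 tetrahydropyran bis-acetal (C1 silyl acetal, C3 methyl acetal)
Product: 17 1-[2-(tert-butyldimethylsilyloxy)-4-(bis(phenylsulfonyl)methyl)-3,4-dihydro-2H-pyran-3-yl]ethanol (2,3-trans and 3,4-trans; C11 epimers), via enol ether 16 (not isolated)
Conditions: Me3SiOTf (1.3 equiv), iPr2NEt (2 equiv), CH2Cl2, −20 to 0 °C; then K2CO3, MeOH, 0 °C
Reagents that add atoms: none
Why: Silyl triflate and amine convert a methyl acetal into an enol ether: the Lewis acid ionises the unhindered, more basic methoxy group at C3, and the resulting oxocarbenium ion can lose a proton only from C4, so the double bond forms at C3=C4 while the hindered silyl acetal at C1 stays. Carbonate in methanol then removes the trimethylsilyl ether at C11 and leaves the anomeric silyl acetal.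

Step 8
Reactants: 17 1-[2-(tert-butyldimethylsilyloxy)-4-(bis(phenylsulfonyl)methyl)-3,4-dihydro-2H-pyran-3-yl]ethanol
Product: 18 1-[2-(tert-butyldimethylsilyloxy)-4-(bis(phenylsulfonyl)methyl)-3,4-dihydro-2H-pyran-3-yl]ethanone
Conditions: Dess–Martin periodinane, NaHCO3, CH2Cl2, 0 °C to rt
Reagents that add atoms: none
Why: Neutral hypervalent-iodine oxidation gives the methyl ketone without the base that would trigger β-elimination of the ring oxygen or retro-Michael loss of the sulfone carbon.

Step 9
Reactants: 18 1-[2-(tert-butyldimethylsilyloxy)-4-(bis(phenylsulfonyl)methyl)-3,4-dihydro-2H-pyran-3-yl]ethanone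
Product: 20 1-[2-(tert-butyldimethylsilyloxy)-4-(bis(phenylsulfonyl)methyl)-3,4-dihydro-2H-pyran-3-yl]vinyl trifluoromethanesulfonate, via dipotassium dianion 19 (not isolated)
Conditions: KN(SiMe3)2 (2.2 equiv), THF, −78 °C; then PhNTf2, −78 to −40 °C
Reagents that add atoms: N-phenylbis(trifluoromethanesulfonimide), O=S(=O)(N(c1ccccc1)S(=O)(=O)C(F)(F)F)C(F)(F)F
Why: The first equivalent of base forms the sulfone carbanion, the second removes a methyl proton under kinetic control, and O-triflation of that enolate gives the 2-triflyloxy-1-alkene. C11a is not touched, so the trans arrangement is kept.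

Step 10
Reactants: 21 isopropenylmagnesium bromide; 22 prop-2-enal
Product: 23 2-methylpenta-1,4-dien-3-ol (racemic)
Conditions: THF, −78 to 0 °C; aq. NH4Cl
Reagents that add atoms: none
Why: 1,2-Addition of the Grignard reagent to the enal gives the bis-allylic carbinol; the racemate suffices because C8 becomes sp2 in step 13.

Step 11
Reactants: 23 2-methylpenta-1,4-dien-3-ol; 20 vinyl triflate
Product: 25 6-[2-(tert-butyldimethylsilyloxy)-4-(bis(phenylsulfonyl)methyl)-3,4-dihydro-2H-pyran-3-yl]-2-methylhepta-1,6-dien-3-ol (C8 epimers), via alkylborane 24 (not isolated)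
Conditions: 23 (1.5 equiv), Sia2BH (2.1 equiv per 23, from BH3·THF and 2-methylbut-2-ene), THF, 0 °C to rt; then 20, PdCl2(dppf)·CH2Cl2 (10 mol%), AsPh3, aq. K3PO4, DMF, rt
Reagents that add atoms: none
Why: The hindered dialkylborane first converts the hydroxyl into a borinate and then hydroborates the monosubstituted vinyl group at its terminus, in preference to the 1,1-disubstituted isopropenyl group. B-alkyl Suzuki–Miyaura coupling with the vinyl triflate forms C10–C11 and installs the exocyclic methylene directly; the free allylic hydroxyl is not ionised by zerovalent palladium in aqueous base.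

Step 12
Reactants: 25 allylic alcohol (C8 epimers)
Product: 26 methyl carbonate of 25: 6-[2-(tert-butyldimethylsilyloxy)-4-(bis(phenylsulfonyl)methyl)-3,4-dihydro-2H-pyran-3-yl]-2-methylhepta-1,6-dien-3-yl methyl carbonate (C8 epimers)
Conditions: ClCO2Me, pyridine, DMAP (cat.), CH2Cl2, 0 °C
Reagents that add atoms: methyl chloroformate, COC(=O)Cl
Why: O-Acylation of the secondary allylic alcohol; pyridine is too weak a base to deprotonate the bis-sulfone, so the carbon acid is left untouched.

Step 13
Reactants: 26 allylic methyl carbonate (C8 epimers)
Product: 27 (Z)-cyclononene-fused dihydropyran with bis(phenylsulfonyl) at C5 and methyl at C7 and methylene at C11 and tert-butyldimethylsilyloxy at C1 (trans ring fusion)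
Conditions: Pd(PPh3)4 (10 mol%), THF, 65 °C, slow addition of 26 (final 0.003 M)
Reagents that add atoms: none
Why: Zerovalent palladium ionises the allylic carbonate with inversion, CO2 is lost, and the methoxide set free deprotonates the bis-sulfone, so electrophile and nucleophile arise together without added base. The closest known reaction type is the palladium-catalysed intramolecular allylic alkylation of bis(sulfonyl)-stabilised carbanions that closes medium and large carbocycles, applied here to a 2-methylallyl unit. The two C8 epimers and the syn and anti π-allyl isomers interconvert by π–σ–π isomerisation faster than they cyclise, and since C8 ends up sp2 the mixture converges on one product. The ring closes by outer-sphere attack of C5 on the primary terminus C6, so all three allyl carbons end up inside the nine-membered ring; attack at C8 would be a 7-exo closure to a seven-membered ring with an isopropenyl group. No stereocentre is formed; the only stereochemical element is the alkene geometry, which is Z because only the π-allyl isomer with the C9 chain anti lets the tether reach C6, and the C7 methyl group lowers the usual penalty for an anti substituent. The step needs C6 over C8 regioselectivity, which the bulky soft nucleophile and the difference between a primary and a secondary allyl terminus should secure. It also needs cyclisation to outrun oligomerisation and β-hydride loss to a diene, which slow addition at high dilution and the geminal sulfonyl groups (Thorpe–Ingold effect) favour.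

Step 14
Reactants: 27 cyclised bis-sulfone
Product: 28 (Z)-cyclononene-fused dihydropyran with methyl at C7 and methylene at C11 and tert-butyldimethylsilyloxy at C1 (C5 now CH2)
Conditions: Na(Hg) (6%), Na2HPO4, MeOH/THF, −20 °C
Reagents that add atoms: none
Why: Buffered dissolving-metal reduction cleaves both C–S bonds by electron transfer and protonation; isolated alkenes, the enol ether and the silyl acetal are not reduced.

Step 15
Reactants: 28 desulfonylated bicycle
Product: 30 C4-formyl derivative of 28 (4-carbaldehyde of the dihydropyran), via iminium chloride 29 (not isolated)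
Conditions: POCl3, DMF, 0 °C to rt; then aq. NaOAc
Reagents that add atoms: N,N-dimethylformamide, CN(C)C=O; water, O
Why: Vilsmeier–Haack formylation: the chloroiminium ion attacks the nucleophilic β-carbon C4 of the enol ether, loss of the C4 proton restores the double bond, and hydrolysis gives the vinylogous formate. The isolated alkenes are not nucleophilic enough to react.

Step 16
Reactants: 30 C4 aldehyde
Product: 31 (7S,8R)-7,8-epoxide of 30
Conditions: D-fructose-derived Shi ketone (0.3 equiv), KHSO5 (as Oxone), K2CO3, Bu4NHSO4, MeCN/CH2(OMe)2, aq. Na2B4O7–Na2EDTA buffer (pH 10.5), 0 °C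
Reagents that add atoms: potassium peroxymonosulfate, [K+].[O-]S(=O)(=O)OO
Why: Shi epoxidation: the chiral dioxirane is electrophilic and should select the trisubstituted alkene over the 1,1-disubstituted one and the formyl-deactivated enol ether. In the spiro transition state the C8 hydrogen points to the catalyst ketal, which for the D-fructose ketone gives 8R (by analogy with 1-arylcycloalkenes), and syn delivery to the Z alkene fixes 7S.

Step 17
Reactants: 31 epoxy aldehyde
Product: 33 C1 acetate: (1R)-1-acetoxy epoxy aldehyde with the acetoxy group trans to the C11a substituent, via lactol 32 (not isolated)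
Conditions: Bu4NF, AcOH, THF, 0 °C; then Ac2O, Et3N, DMAP, 0 °C
Reagents that add atoms: acetic anhydride, CC(=O)OC(C)=O
Why: Buffered fluoride cleaves the anomeric silyl ether without acid, and the lactol is stable at this stage because the formyl group makes its ring-opened form a stabilised vinylogous acid that recloses. Acetylation of the equilibrating lactol should trap the anomer with the axial acetoxy group trans to the C11a substituent (anomeric effect and less crowding).

Step 18
Reactants: 33 C1 acetate epoxy aldehyde
Product: 35 (12S)-homoallylic alcohol: C4 carries CH(OH)CH2CH=CH2, via borinate 34 (not isolated)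
Conditions: (−)-Ipc2B(allyl), Et2O, −78 °C; then pH 7 phosphate buffer, MeOH, 30% H2O2, 0 °C
Reagents that add atoms: (−)-B-allyldiisopinocampheylborane, C=CCB([C@@H]1C[C@@H]2C[C@H]([C@H]1C)C2(C)C)[C@@H]1C[C@@H]2C[C@H]([C@H]1C)C2(C)C
Why: Brown allylation through a chair transition state: the reagent from (+)-α-pinene adds to the aldehyde face that gives the S carbinol when the aldehyde substituent outranks allyl, as it does here. The reagent is not Lewis acidic enough to open the epoxide or the acylal.

Step 19
Reactants: 35 (12S)-homoallylic alcohol
Product: 36 1,12-diacetate with a terminal alkene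
Conditions: Ac2O, pyridine, DMAP (cat.), CH2Cl2, 0 °C
Reagents that add atoms: acetic anhydride, CC(=O)OC(C)=O
Why: Base-mediated O-acetylation caps the acid-sensitive carbinol that is allylic to the enol ether before any further handling.

Step 20
Reactants: 36 1,12-diacetate; 37 methyl methacrylate
Product: 38 CNP0184381.3 (target)
Conditions: 37 (10 equiv), second-generation Hoveyda–Grubbs catalyst (H2IMes)Cl2Ru=CH(C6H4-2-OiPr) (10 mol%), CH2Cl2, 40 °C
Reagents that add atoms: none
Why: Cross-metathesis of the monosubstituted alkene with the methacrylate should give the E-trisubstituted enoate. The C11 methylene and the trisubstituted enol ether are too hindered to compete, and ring closure onto C11 would need a bridgehead alkene.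

## Compound list

1 | tert-butyl(but-3-en-1-yloxy)dimethylsilane | C=CCCO[Si](C)(C)C(C)(C)C | starting material
2 | (E)-but-2-enal | C/C=C/C=O | starting material
3 | (E)-5-[(tert-butyldimethylsilyl)oxy]pent-2-enal | O=C/C=C/CCO[Si](C)(C)C(C)(C)C | intermediate
4 | bis(phenylsulfonyl)methane | O=S(=O)(CS(=O)(=O)c1ccccc1)c1ccccc1 | starting material
5 | (S)-3-[bis(phenylsulfonyl)methyl]-5-[(tert-butyldimethylsilyl)oxy]pentanal | O=CC[C@H](CCO[Si](C)(C)C(C)(C)C)C(S(=O)(=O)c1ccccc1)S(=O)(=O)c1ccccc1 | intermediate (not isolated)
6 | (S)-tert-butyl{[3-(bis(phenylsulfonyl)methyl)-5,5-dimethoxypentyl]oxy}dimethylsilane | COC(OC)C[C@H](CCO[Si](C)(C)C(C)(C)C)C(S(=O)(=O)c1ccccc1)S(=O)(=O)c1ccccc1 | intermediate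
7 | (S)-3-[bis(phenylsulfonyl)methyl]-5,5-dimethoxypentan-1-ol | OCC[C@@H](CC(OC)OC)C(S(=O)(=O)c1ccccc1)S(=O)(=O)c1ccccc1 | intermediate
8 | (R)-3-[bis(phenylsulfonyl)methyl]-5,5-dimethoxypentanoic acid | OC(=O)C[C@@H](CC(OC)OC)C(S(=O)(=O)c1ccccc1)S(=O)(=O)c1ccccc1 | intermediate (not isolated)
9 | (4R)-4-[bis(phenylsulfonyl)methyl]-6-methoxytetrahydro-2H-pyran-2-one (both C6 epimers) | COC1C[C@@H](C(S(=O)(=O)c2ccccc2)S(=O)(=O)c2ccccc2)CC(=O)O1 | intermediate
10 | acetaldehyde | CC=O | starting material
11 | dilithium salt of 9 (sulfone carbanion and lactone enolate) | [Li+].[Li+].COC1C[C@@H]([C-](S(=O)(=O)c2ccccc2)S(=O)(=O)c2ccccc2)C=C([O-])O1 | intermediate (not isolated)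
12 | dilithium aldolate (3,4-trans; sulfone carbanion and C11 alkoxide) | [Li+].[Li+].COC1C[C@@H]([C-](S(=O)(=O)c2ccccc2)S(=O)(=O)c2ccccc2)[C@H](C(C)[O-])C(=O)O1 | intermediate (not isolated)
13 | 3,4-trans-4-[bis(phenylsulfonyl)methyl]-6-methoxy-3-[1-(trimethylsilyloxy)ethyl]tetrahydro-2H-pyran-2-one (C3 and C11 epimers) | COC1C[C@@H](C(S(=O)(=O)c2ccccc2)S(=O)(=O)c2ccccc2)[C@H](C(C)O[Si](C)(C)C)C(=O)O1 | intermediate
14 | diisobutylaluminium lactolate of 13 | COC1C[C@@H](C(S(=O)(=O)c2ccccc2)S(=O)(=O)c2ccccc2)[C@H](C(C)O[Si](C)(C)C)[C@@H](O[Al](CC(C)C)CC(C)C)O1 | intermediate (not isolated)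
15 | 2-(tert-butyldimethylsilyloxy)-4-[bis(phenylsulfonyl)methyl]-6-methoxy-3-[1-(trimethylsilyloxy)ethyl]tetrahydropyran (2,3-trans and 3,4-trans) | COC1C[C@@H](C(S(=O)(=O)c2ccccc2)S(=O)(=O)c2ccccc2)[C@H](C(C)O[Si](C)(C)C)[C@@H](O[Si](C)(C)C(C)(C)C)O1 | intermediate
16 | 2-(tert-butyldimethylsilyloxy)-4-[bis(phenylsulfonyl)methyl]-3-[1-(trimethylsilyloxy)ethyl]-3,4-dihydro-2H-pyran | CC(O[Si](C)(C)C)[C@@H]1[C@@H](O[Si](C)(C)C(C)(C)C)OC=C[C@H]1C(S(=O)(=O)c1ccccc1)S(=O)(=O)c1ccccc1 | intermediate (not isolated)
17 | 1-[2-(tert-butyldimethylsilyloxy)-4-(bis(phenylsulfonyl)methyl)-3,4-dihydro-2H-pyran-3-yl]ethanol (2,3-trans and 3,4-trans; C11 epimers) | CC(O)[C@@H]1[C@@H](O[Si](C)(C)C(C)(C)C)OC=C[C@H]1C(S(=O)(=O)c1ccccc1)S(=O)(=O)c1ccccc1 | intermediate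
18 | 1-[2-(tert-butyldimethylsilyloxy)-4-(bis(phenylsulfonyl)methyl)-3,4-dihydro-2H-pyran-3-yl]ethanone | CC(=O)[C@@H]1[C@@H](O[Si](C)(C)C(C)(C)C)OC=C[C@H]1C(S(=O)(=O)c1ccccc1)S(=O)(=O)c1ccccc1 | intermediate
19 | dipotassium salt of 18 (sulfone carbanion and methyl-side enolate) | [K+].[K+].C=C([O-])[C@@H]1[C@@H](O[Si](C)(C)C(C)(C)C)OC=C[C@H]1[C-](S(=O)(=O)c1ccccc1)S(=O)(=O)c1ccccc1 | intermediate (not isolated)
20 | 1-[2-(tert-butyldimethylsilyloxy)-4-(bis(phenylsulfonyl)methyl)-3,4-dihydro-2H-pyran-3-yl]vinyl trifluoromethanesulfonate | C=C(OS(=O)(=O)C(F)(F)F)[C@@H]1[C@@H](O[Si](C)(C)C(C)(C)C)OC=C[C@H]1C(S(=O)(=O)c1ccccc1)S(=O)(=O)c1ccccc1 | intermediate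
21 | isopropenylmagnesium bromide | C=C(C)[Mg]Br | starting material
22 | prop-2-enal (acrolein) | C=CC=O | starting material
23 | 2-methylpenta-1,4-dien-3-ol (racemic) | C=CC(O)C(C)=C | intermediate
24 | O,C-bis(disiamylboryl) adduct of 23 (boron on the terminal carbon of the former vinyl group) | C=C(C)C(OB(C(C)C(C)C)C(C)C(C)C)CCB(C(C)C(C)C)C(C)C(C)C | intermediate (not isolated)
25 | 6-[2-(tert-butyldimethylsilyloxy)-4-(bis(phenylsulfonyl)methyl)-3,4-dihydro-2H-pyran-3-yl]-2-methylhepta-1,6-dien-3-ol (C8 epimers) | C=C(CCC(O)C(C)=C)[C@@H]1[C@@H](O[Si](C)(C)C(C)(C)C)OC=C[C@H]1C(S(=O)(=O)c1ccccc1)S(=O)(=O)c1ccccc1 | intermediate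
26 | methyl carbonate of 25 (C8 epimers); precursor of the key step | C=C(CCC(OC(=O)OC)C(C)=C)[C@@H]1[C@@H](O[Si](C)(C)C(C)(C)C)OC=C[C@H]1C(S(=O)(=O)c1ccccc1)S(=O)(=O)c1ccccc1 | intermediate
27 | 5,5-bis(phenylsulfonyl) (Z)-cyclononene-fused dihydropyran silyl acetal; product of the key step | C=C1CC/C=C(C)\CC(S(=O)(=O)c3ccccc3)(S(=O)(=O)c3ccccc3)[C@@H]2C=CO[C@H](O[Si](C)(C)C(C)(C)C)[C@@H]12 | intermediate
28 | desulfonylated (Z)-cyclononene-fused dihydropyran silyl acetal | C=C1CC/C=C(C)\CC[C@@H]2C=CO[C@H](O[Si](C)(C)C(C)(C)C)[C@@H]12 | intermediate
29 | C4 (dimethyliminio)methyl chloride of 28 | C=C1CC/C=C(C)\CC[C@@H]2C(C=[N+](C)C)=CO[C@H](O[Si](C)(C)C(C)(C)C)[C@@H]12.[Cl-] | intermediate (not isolated)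
30 | C4 carbaldehyde of 28 | C=C1CC/C=C(C)\CC[C@@H]2C(C=O)=CO[C@H](O[Si](C)(C)C(C)(C)C)[C@@H]12 | intermediate
31 | (7S,8R)-epoxy C4 carbaldehyde silyl acetal | C=C1CC[C@H]2O[C@@]2(C)CC[C@@H]2C(C=O)=CO[C@H](O[Si](C)(C)C(C)(C)C)[C@@H]12 | intermediate
32 | epoxy C4 carbaldehyde lactol (C1 anomers) | C=C1CC[C@H]2O[C@@]2(C)CC[C@@H]2C(C=O)=COC(O)[C@@H]12 | intermediate (not isolated)
33 | (1R)-1-acetoxy epoxy C4 carbaldehyde | C=C1CC[C@H]2O[C@@]2(C)CC[C@@H]2C(C=O)=CO[C@H](OC(C)=O)[C@@H]12 | intermediate
34 | diisopinocampheylborinate of the (12S)-homoallylic alcohol | C=C1CC[C@H]2O[C@@]2(C)CC[C@@H]2C([C@H](CC=C)OB([C@@H]3C[C@@H]4C[C@H]([C@H]3C)C4(C)C)[C@@H]3C[C@@H]4C[C@H]([C@H]3C)C4(C)C)=CO[C@H](OC(C)=O)[C@@H]12 | intermediate (not isolated)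
35 | (12S)-homoallylic alcohol with C1 acetate | C=C1CC[C@H]2O[C@@]2(C)CC[C@@H]2C([C@H](CC=C)O)=CO[C@H](OC(C)=O)[C@@H]12 | intermediate
36 | 1,12-diacetate with terminal alkene | C=C1CC[C@H]2O[C@@]2(C)CC[C@@H]2C([C@H](CC=C)OC(C)=O)=CO[C@H](OC(C)=O)[C@@H]12 | intermediate
37 | methyl methacrylate | C=C(C)C(=O)OC | starting material
38 | CNP0184381.3 (1R,4aS,7S,8R,11aR,12S) | C=C1CC[C@H]2O[C@@]2(C)CC[C@@H]2C([C@H](C/C=C(\C)C(=O)OC)OC(C)=O)=CO[C@H](OC(C)=O)[C@@H]12 | target

## Step count and least certain steps

Total: 20 steps. Longest linear sequence: 19 steps (steps 1–9 and 11–20; step 10 makes the side fragment 23).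

Step 13 (key step). The most likely failures are attack at the secondary terminus C8 (seven-membered ring), β-hydride loss from the π-allyl complex to a diene, and intermolecular alkylation. All three arise because closing a nine-membered ring is slow and the nucleophile is a hindered tertiary carbanion. The fallback forms C5–C6 intermolecularly and closes the ring at C7=C8 by metathesis. Starting from 20, the sulfone carbanion (NaH, DMF) is alkylated with 3-bromo-2-methylpropene to give the C5-methallyl vinyl triflate F1. Negishi coupling of F1 with but-3-enylzinc bromide (PdCl2(dppf)) gives the metathesis substrate F2. Ring-closing metathesis of F2 with the second-generation Hoveyda–Grubbs catalyst (H2IMes)Cl2Ru=CH(C6H4-2-OiPr) at high dilution should join the vinyl group to the methallyl alkene and give the Z-cyclononene 27, where the route is rejoined.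

Step 7. The risk is ionisation at C1 instead of C3, with loss of the silyloxy group, which would scramble the acetal or give the regioisomeric enol ether; silyl triflates distinguish two acetal oxygens only by basicity and hindrance. The fallback makes the enol ether while C1 is still a carbonyl, so that only C3 can ionise. Starting from 13, Me3SiOTf and iPr2NEt convert the pseudo-ester into the enol lactone F3. iBu2AlH at −78 °C followed by tBuMe2SiOTf and 2,6-lutidine then gives 16, and K2CO3 in methanol gives 17, where the route is rejoined.

Step 11. The risks are hydroboration of the isopropenyl group of 23 alongside the vinyl group, and slow transfer of the primary alkyl group from a hindered borane, which leaves the triflate to decompose. The fallback builds the chain from an ester and adds the isopropenyl unit last. Starting from 20, Negishi coupling with (3-ethoxy-3-oxopropyl)zinc bromide (PdCl2(dppf)) gives the ethyl ester F4. iBu2AlH at −78 °C reduces F4 to the aldehyde F5. Excess CH2=C(CH3)MgBr at −78 °C then gives 25, where the route is rejoined.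

Step 15. The risk is acid-induced loss of the anomeric silyl group, or ionisation at C1 by the HCl that the formylation releases, followed by decomposition of the enol ether. The fallback acylates under buffered conditions. Starting from 28, trichloroacetyl chloride and pyridine give the C4 trichloromethyl ketone F6. K2CO3 in methanol cleaves it in a haloform-type reaction to the methyl ester F7. iBu2AlH reduces F7 to the allylic alcohol F8, and MnO2 oxidises F8 to 30, where the route is rejoined.

Step 16. The risk is poor facial selectivity, because the conformation of the nine-membered ring may expose one face of the alkene so strongly that the catalyst cannot override it; slow oxidation of the C11 methylene is a lesser risk. If the ring favours the wrong face, the fallback inverts the sense of a substrate-controlled attack. Starting from 30, N-bromosuccinimide in aqueous THF gives the bromohydrin F9 (bromine at C8 on the exposed face, hydroxyl at C7 anti to it). K2CO3 in methanol closes F9 with inversion at C8 to the epoxide 31, where the route is rejoined. If the ring favours the desired face, a plain dioxirane or peracid would serve.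

Step 20. The risk is slow or incomplete cross-metathesis with the hindered methacrylate, which gives time for alkene migration or catalyst loss on the enol ether. The fallback attaches the whole side chain in one carbon–carbon bond formation. Starting from 33, a vinylogous Mukaiyama aldol reaction with the silyl dienolate F10 (from methyl tiglate, LiN(iPr)2 and tBuMe2SiCl) is run at −78 °C. The promoter is the N-tosylvaline-derived oxazaborolidinone enantiomer that delivers the 12S alcohol. This gives the hydroxy enoate F11, and acetylation (Ac2O, pyridine, DMAP) gives 38.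

## Further compounds

F1 | step 13 | C5-(2-methylallyl) derivative of vinyl triflate 20 | C=C(OS(=O)(=O)C(F)(F)F)[C@@H]1[C@@H](O[Si](C)(C)C(C)(C)C)OC=C[C@H]1C(CC(C)=C)(S(=O)(=O)c1ccccc1)S(=O)(=O)c1ccccc1
F2 | step 13 | metathesis substrate with hexa-1,5-dien-2-yl group on C11a and 2-methylallyl group on C5 | C=CCCC(=C)[C@@H]1[C@@H](O[Si](C)(C)C(C)(C)C)OC=C[C@H]1C(CC(C)=C)(S(=O)(=O)c1ccccc1)S(=O)(=O)c1ccccc1
F3 | step 7 | 3,4-trans-4-[bis(phenylsulfonyl)methyl]-3-[1-(trimethylsilyloxy)ethyl]-3,4-dihydro-2H-pyran-2-one | CC(O[Si](C)(C)C)[C@@H]1C(=O)OC=C[C@H]1C(S(=O)(=O)c1ccccc1)S(=O)(=O)c1ccccc1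
F4 | step 11 | ethyl 4-[2-(tert-butyldimethylsilyloxy)-4-(bis(phenylsulfonyl)methyl)-3,4-dihydro-2H-pyran-3-yl]pent-4-enoate | C=C(CCC(=O)OCC)[C@@H]1[C@@H](O[Si](C)(C)C(C)(C)C)OC=C[C@H]1C(S(=O)(=O)c1ccccc1)S(=O)(=O)c1ccccc1
F5 | step 11 | 4-[2-(tert-butyldimethylsilyloxy)-4-(bis(phenylsulfonyl)methyl)-3,4-dihydro-2H-pyran-3-yl]pent-4-enal | C=C(CCC=O)[C@@H]1[C@@H](O[Si](C)(C)C(C)(C)C)OC=C[C@H]1C(S(=O)(=O)c1ccccc1)S(=O)(=O)c1ccccc1
F6 | step 15 | C4 trichloroacetyl derivative of 28 | C=C1CC/C=C(C)\CC[C@@H]2C(C(=O)C(Cl)(Cl)Cl)=CO[C@H](O[Si](C)(C)C(C)(C)C)[C@@H]12
F7 | step 15 | C4 methyl ester derivative of 28 | C=C1CC/C=C(C)\CC[C@@H]2C(C(=O)OC)=CO[C@H](O[Si](C)(C)C(C)(C)C)[C@@H]12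
F8 | step 15 | C4 hydroxymethyl derivative of 28 | C=C1CC/C=C(C)\CC[C@@H]2C(CO)=CO[C@H](O[Si](C)(C)C(C)(C)C)[C@@H]12
F9 | step 16 | 8-bromo-7-hydroxy derivative of 30 (anti bromohydrin) | C=C1CC[C@H](Br)[C@@](C)(O)CC[C@@H]2C(C=O)=CO[C@H](O[Si](C)(C)C(C)(C)C)[C@@H]12
F10 | step 20 | tert-butyl[(1-methoxy-2-methylbuta-1,3-dien-1-yl)oxy]dimethylsilane | C=CC(C)=C(OC)O[Si](C)(C)C(C)(C)C
F11 | step 20 | (12S)-12-hydroxy precursor of 38 (C1 acetate, free C12 hydroxyl, complete enoate chain) | C=C1CC[C@H]2O[C@@]2(C)CC[C@@H]2C([C@H](C/C=C(\C)C(=O)OC)O)=CO[C@H](OC(C)=O)[C@@H]12
A1 | alternative 1 | epoxy cyclonona-fused β-keto δ-lactone with nitrile at C4 | O=C1CC[C@H]2O[C@@]2(C)CC[C@@H]2[C@@H](C#N)COC(=O)[C@@H]12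
A2 | alternative 2 | (Z)-cyclononenone with 3-(silyloxy)prop-1-en-2-yl at C4a and silyloxymethyl at C11a, trans | O=C1CC/C=C(C)\CC[C@H](C(=C)CO[Si](C)(C)C(C)(C)C)[C@H]1CO[Si](C)(C)C(C)(C)C
A3 | alternative 3 | cyclonona-fused dihydropyran methyl acetal with C4 methyl ester and C11 dioxolane | C12(OCCO1)CC/C=C(C)\CC[C@@H]3C(C(=O)OC)=CO[C@H](OC)[C@@H]23
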